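**Plan**
Retrosynthesis: after removal of two aryl silyl ethers, ring A is cut in one stroke at C8–C8a, C4a–C5, C5–C6 and C7–C8, giving a 6-aryl-2-(α-diazoacyl)-4-pyranone and a silyl ynol ether.
This cut is possible because ring A reads 5-OH, 6-H, 7-O, 8-prenyl around the C4a–C8a edge of the pyranone, the pattern that a vinylketene (pyranone C2=C3 plus ketene) and an oxygenated alkyne produce.
The diazo ketone goes back through a ketone and a Weinreb amide to a 1,3,5-triketone (pyranone O1–C bond), an aroylacetone and the ring B acetophenone, whose two prenyl groups come from a double Stille coupling.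
Forward: ring B is dressed first, the pyranone (ring C) is closed by cyclodehydration, the diazo side chain is attached, ring A is annulated last, and one desilylation ends the route.
Stereochemistry: the target has no stereocentre and no stereodefined double bond, so nothing has to be controlled.

Key step: step 8

Remark: ring A atoms are given in flavone numbering throughout; compounds 1, 2, 7 and 10 are taken as catalogue chemicals.

**Step 1**
Reactants: 1 3,5-dibromo-4-hydroxyacetophenone; 2 tributyl(3-methylbut-2-enyl)stannane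
Product: 3 1-[4-hydroxy-3,5-bis(3-methylbut-2-enyl)phenyl]ethanone
Conditions: 2 (2.5 equiv), Pd(PPh3)4 (5 mol %), DMF, 100 °C
Reagents that add atoms: none
Why: Twofold Stille coupling at the C–Br bonds of an acetyl-deactivated ring; allylstannanes of this kind transfer the allyl group through the unsubstituted terminus, so the linear prenyl group should result, and the neutral conditions tolerate the free phenol and the ketone.

**Step 2**
Reactants: 3 1-[4-hydroxy-3,5-bis(3-methylbut-2-enyl)phenyl]ethanone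
Product: 4 1-[3,5-bis(3-methylbut-2-enyl)-4-(triisopropylsilyloxy)phenyl]ethanone
Conditions: TIPSCl, imidazole, DMF, 50 °C
Reagents that add atoms: triisopropylsilyl chloride, CC(C)[Si](Cl)(C(C)C)C(C)C
Why: Imidazole-promoted silylation of a phenol; the bulky silyl ether, further shielded by the two ortho prenyl groups, should withstand the ethoxide, amide bases, Grignard reagent and catalytic acid of the later steps and still fall to fluoride at the end.

**Step 3**
Reactants: 4 1-[3,5-bis(3-methylbut-2-enyl)-4-(triisopropylsilyloxy)phenyl]ethanone; 5 ethyl acetate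
Product: 6 1-[3,5-bis(3-methylbut-2-enyl)-4-(triisopropylsilyloxy)phenyl]butane-1,3-dione
Conditions: NaH, EtOAc (excess), THF, 65 °C; then aq HCl
Reagents that add atoms: none
Why: Crossed Claisen condensation of the methyl ketone enolate with ethyl acetate, pulled to completion by deprotonation of the 1,3-diketone that forms.

**Step 4**
Reactants: 6 1-[3,5-bis(3-methylbut-2-enyl)-4-(triisopropylsilyloxy)phenyl]butane-1,3-dione; 7 N,N'-dimethoxy-N,N'-dimethyloxamide
Product: 9 6-[3,5-bis(3-methylbut-2-enyl)-4-(triisopropylsilyloxy)phenyl]-N-methoxy-N-methyl-4-oxo-4H-pyran-2-carboxamide, via triketo Weinreb amide 8 (not isolated)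
Conditions: LDA (2.2 equiv), THF, −78 to 0 °C; 7, −78 to −20 °C; AcOH; then TsOH·H2O (10 mol %), toluene, 70 °C
Reagents that add atoms: none
Why: The terminal carbon of the diketone dianion is acylated by one Weinreb carbonyl of the oxamide, whose chelated tetrahedral adduct blocks a second addition, and the resulting 1,3,5-triketone undergoes acid-catalysed cyclodehydration to the 4-pyranone under conditions (catalytic acid, aprotic solvent) that spare the prenyl groups and the silyl ether.

**Step 5**
Reactants: 9 6-[3,5-bis(3-methylbut-2-enyl)-4-(triisopropylsilyloxy)phenyl]-N-methoxy-N-methyl-4-oxo-4H-pyran-2-carboxamide; 10 5-bromo-2-methylpent-2-ene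
Product: 12 2-[3,5-bis(3-methylbut-2-enyl)-4-(triisopropylsilyloxy)phenyl]-6-(5-methylhex-4-enoyl)-4H-pyran-4-one, via (4-methylpent-3-enyl)magnesium bromide 11 (not isolated)
Conditions: 10, Mg, THF, rt; then 9, THF, −78 to −40 °C; 1 M HCl
Reagents that add atoms: none
Why: Weinreb ketone synthesis, in which the Grignard reagent adds once to the amide carbonyl (the most electrophilic site, being conjugated to the electron-poor pyranone) and the magnesium chelate holds until work-up, while the low temperature keeps the vinylogous ester carbonyl and the ring carbons of the pyranone out of play.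

**Step 6**
Reactants: 12 2-[3,5-bis(3-methylbut-2-enyl)-4-(triisopropylsilyloxy)phenyl]-6-(5-methylhex-4-enoyl)-4H-pyran-4-one
Product: 14 2-(2-diazo-5-methylhex-4-enoyl)-6-[3,5-bis(3-methylbut-2-enyl)-4-(triisopropylsilyloxy)phenyl]-4H-pyran-4-one, via trifluoroacetyl ketone 13 (not isolated)
Conditions: LiHMDS, THF, −78 °C; CF3CO2CH2CF3; then 4-acetamidobenzenesulfonyl azide, Et3N, H2O (1 equiv), MeCN, rt
Reagents that add atoms: 4-acetamidobenzenesulfonyl azide, CC(=O)Nc1ccc(cc1)S(=O)(=O)N=[N+]=[N-]
Why: Detrifluoroacetylative (Regitz-type) diazo transfer, in which the lithium enolate is trifluoroacetylated, the activated 1,3-dicarbonyl takes up the azide and the triazene collapses with transfer of the trifluoroacetyl group to the sulfonamide nitrogen, leaving the diazo group on the only enolisable carbon.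

**Step 7**
Reactants: 15 acetylene
Product: 18 (triisopropylsilyloxy)acetylene, via ethynyllithium 16 (not isolated), via lithium ethynolate 17 (not isolated)
Conditions: n-BuLi, THF, −78 °C; t-BuOOLi (from t-BuOOH and LiHMDS), −78 to −20 °C; TIPSOTf, −78 to 0 °C
Reagents that add atoms: tert-butyl hydroperoxide, CC(C)(C)OO; triisopropylsilyl trifluoromethanesulfonate, CC(C)[Si](OS(=O)(=O)C(F)(F)F)(C(C)C)C(C)C
Why: Oxidation of a lithium acetylide by lithium tert-butyl peroxide (attack of the acetylide on peroxide oxygen with loss of tert-butoxide) gives the ynolate, which the bulky silyl triflate traps on oxygen instead of carbon; the acetylide is kept at or below −20 °C so that it does not disproportionate to Li2C2.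

**Step 8**
Reactants: 14 2-(2-diazo-5-methylhex-4-enoyl)-6-[3,5-bis(3-methylbut-2-enyl)-4-(triisopropylsilyloxy)phenyl]-4H-pyran-4-one; 18 (triisopropylsilyloxy)acetylene
Product: 23 5-hydroxy-8-(3-methylbut-2-enyl)-2-[3,5-bis(3-methylbut-2-enyl)-4-(triisopropylsilyloxy)phenyl]-7-(triisopropylsilyloxy)-4H-chromen-4-one, via ketene 19 (not isolated), via cyclobutenone 20 (not isolated), via dienylketene 21 (not isolated), via cyclohexadienone 22 (not isolated)
Conditions: 18 (3 equiv), degassed ClCH2CH2Cl, 440 nm LEDs, 20 °C; then 80 °C in the dark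
Reagents that add atoms: none
Why: Proposed new method: light absorbed only by the diazo ketone expels dinitrogen and the pyranonyl group shifts to the diazo carbon (Wolff rearrangement, C8–C8a) to give ketene 19, whose carbonyl carbon is attacked by the unsubstituted, nucleophilic carbon of the ynol ether, so that the [2+2] adduct 20 holds C5–C6 and C7–C8 with the siloxy group at C7. Heating opens 20 by four-electron electrocyclic cleavage to dienylketene 21, ring A closes by a thermal six-electron disrotatory electrocyclisation of the ketene carbon onto pyranone C3 (C4a–C5), and enolisation of 22 gives the hydrogen-bonded 5-phenol. The closest known reaction is the Danheiser benzannulation of aryl and heteroaryl diazo ketones with siloxyalkynes under photochemical Wolff conditions, together with ketene–siloxyalkyne cycloadditions that lead to resorcinol monosilyl ethers; a 4-pyranon-2-yl migrating group and a diazo carbon bearing a CH2 group have not been tried. No stereocentre remains in 23, because the sp3 centres of 20 and 22 are racemic and vanish on ring opening and enolisation, and the ring opening of 20 is reversible, so the dienylketene isomer with the pyranonyl group cis to the ketene drains through the closure. The step needs the orientation of alkyne addition, which the oxygen-polarised triple bond secures, and the prenyl group at C8, which is fixed because it sits on the diazo carbon that becomes bonded to C8a. The Wolff shift must outrun 1,2-hydride migration, which concerted nitrogen loss from the s-Z diazo ketone at 20 °C and the excess alkyne are meant to favour, and 440 nm light leaves the 4-pyranone and the flavone product unexcited.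

**Step 9**
Reactants: 23 5-hydroxy-8-(3-methylbut-2-enyl)-2-[3,5-bis(3-methylbut-2-enyl)-4-(triisopropylsilyloxy)phenyl]-7-(triisopropylsilyloxy)-4H-chromen-4-one
Product: 24 Epimedonin L
Conditions: Bu4NF, AcOH, THF, 0 °C to rt
Reagents that add atoms: none
Why: Fluoride-driven cleavage of both aryl silyl ethers; the acetic acid buffer keeps the phenoxides from oxidising, and no acid strong enough to cyclise the 8-prenyl group onto O7 is present.

**Compound list**
1 | 3,5-dibromo-4-hydroxyacetophenone | CC(=O)c1cc(Br)c(O)c(Br)c1 | starting material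
2 | tributyl(3-methylbut-2-enyl)stannane | CCCC[Sn](CCCC)(CCCC)CC=C(C)C | starting material
3 | 1-[4-hydroxy-3,5-bis(3-methylbut-2-enyl)phenyl]ethanone | CC(=O)c1cc(CC=C(C)C)c(O)c(CC=C(C)C)c1 | intermediate
4 | 1-[3,5-bis(3-methylbut-2-enyl)-4-(triisopropylsilyloxy)phenyl]ethanone | CC(=O)c1cc(CC=C(C)C)c(O[Si](C(C)C)(C(C)C)C(C)C)c(CC=C(C)C)c1 | intermediate
5 | ethyl acetate | CCOC(C)=O | starting material
6 | 1-[3,5-bis(3-methylbut-2-enyl)-4-(triisopropylsilyloxy)phenyl]butane-1,3-dione | CC(=O)CC(=O)c1cc(CC=C(C)C)c(O[Si](C(C)C)(C(C)C)C(C)C)c(CC=C(C)C)c1 | intermediate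
7 | N,N'-dimethoxy-N,N'-dimethyloxamide | CON(C)C(=O)C(=O)N(C)OC | starting material
8 | 6-[3,5-bis(3-methylbut-2-enyl)-4-(triisopropylsilyloxy)phenyl]-N-methoxy-N-methyl-2,4,6-trioxohexanamide (triketo Weinreb amide, not isolated) | CON(C)C(=O)C(=O)CC(=O)CC(=O)c1cc(CC=C(C)C)c(O[Si](C(C)C)(C(C)C)C(C)C)c(CC=C(C)C)c1 | intermediate
9 | 6-[3,5-bis(3-methylbut-2-enyl)-4-(triisopropylsilyloxy)phenyl]-N-methoxy-N-methyl-4-oxo-4H-pyran-2-carboxamide | CON(C)C(=O)c1cc(=O)cc(-c2cc(CC=C(C)C)c(O[Si](C(C)C)(C(C)C)C(C)C)c(CC=C(C)C)c2)o1 | intermediate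
10 | 5-bromo-2-methylpent-2-ene | CC(C)=CCCBr | starting material
11 | (4-methylpent-3-enyl)magnesium bromide (not isolated) | CC(C)=CCC[Mg]Br | intermediate
12 | 2-[3,5-bis(3-methylbut-2-enyl)-4-(triisopropylsilyloxy)phenyl]-6-(5-methylhex-4-enoyl)-4H-pyran-4-one | CC(C)=CCCC(=O)c1cc(=O)cc(-c2cc(CC=C(C)C)c(O[Si](C(C)C)(C(C)C)C(C)C)c(CC=C(C)C)c2)o1 | intermediate
13 | 2-[3,5-bis(3-methylbut-2-enyl)-4-(triisopropylsilyloxy)phenyl]-6-[5-methyl-2-(trifluoroacetyl)hex-4-enoyl]-4H-pyran-4-one (trifluoroacetyl ketone, not isolated) | CC(C)=CCC(C(=O)C(F)(F)F)C(=O)c1cc(=O)cc(-c2cc(CC=C(C)C)c(O[Si](C(C)C)(C(C)C)C(C)C)c(CC=C(C)C)c2)o1 | intermediate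
14 | 2-(2-diazo-5-methylhex-4-enoyl)-6-[3,5-bis(3-methylbut-2-enyl)-4-(triisopropylsilyloxy)phenyl]-4H-pyran-4-one | CC(C)=CCC(=[N+]=[N-])C(=O)c1cc(=O)cc(-c2cc(CC=C(C)C)c(O[Si](C(C)C)(C(C)C)C(C)C)c(CC=C(C)C)c2)o1 | intermediate
15 | acetylene | C#C | starting material
16 | ethynyllithium (not isolated) | [Li]C#C | intermediate
17 | lithium ethynolate (not isolated) | [Li+].[O-]C#C | intermediate
18 | (triisopropylsilyloxy)acetylene | C#CO[Si](C(C)C)(C(C)C)C(C)C | intermediate
19 | 2-{6-[3,5-bis(3-methylbut-2-enyl)-4-(triisopropylsilyloxy)phenyl]-4-oxo-4H-pyran-2-yl}-5-methylhexa-1,4-dien-1-one (ketene, not isolated) | CC(C)=CCC(=C=O)c1cc(=O)cc(-c2cc(CC=C(C)C)c(O[Si](C(C)C)(C(C)C)C(C)C)c(CC=C(C)C)c2)o1 | intermediate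
20 | 4-{6-[3,5-bis(3-methylbut-2-enyl)-4-(triisopropylsilyloxy)phenyl]-4-oxo-4H-pyran-2-yl}-4-(3-methylbut-2-enyl)-3-(triisopropylsilyloxy)cyclobut-2-en-1-one (racemic, not isolated) | O=C1C=C(O[Si](C(C)C)(C(C)C)C(C)C)C1(CC=C(C)C)c2cc(=O)cc(-c3cc(CC=C(C)C)c(O[Si](C(C)C)(C(C)C)C(C)C)c(CC=C(C)C)c3)o2 | intermediate
21 | 4-{6-[3,5-bis(3-methylbut-2-enyl)-4-(triisopropylsilyloxy)phenyl]-4-oxo-4H-pyran-2-yl}-7-methyl-3-(triisopropylsilyloxy)octa-1,3,6-trien-1-one, pyranonyl cis to the ketene (dienylketene, not isolated) | O=C=C/C(O[Si](C(C)C)(C(C)C)C(C)C)=C(/CC=C(C)C)c1cc(=O)cc(-c2cc(CC=C(C)C)c(O[Si](C(C)C)(C(C)C)C(C)C)c(CC=C(C)C)c2)o1 | intermediate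
22 | 8-(3-methylbut-2-enyl)-2-[3,5-bis(3-methylbut-2-enyl)-4-(triisopropylsilyloxy)phenyl]-7-(triisopropylsilyloxy)-4aH-chromene-4,5-dione (racemic keto tautomer, not isolated) | O=C1C=C(O[Si](C(C)C)(C(C)C)C(C)C)C(CC=C(C)C)=C2OC(-c3cc(CC=C(C)C)c(O[Si](C(C)C)(C(C)C)C(C)C)c(CC=C(C)C)c3)=CC(=O)C12 | intermediate
23 | 5-hydroxy-8-(3-methylbut-2-enyl)-2-[3,5-bis(3-methylbut-2-enyl)-4-(triisopropylsilyloxy)phenyl]-7-(triisopropylsilyloxy)-4H-chromen-4-one | CC(C)=CCc1cc(-c2cc(=O)c3c(O)cc(O[Si](C(C)C)(C(C)C)C(C)C)c(CC=C(C)C)c3o2)cc(CC=C(C)C)c1O[Si](C(C)C)(C(C)C)C(C)C | intermediate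
24 | Epimedonin L, 5,7-dihydroxy-2-[4-hydroxy-3,5-bis(3-methylbut-2-enyl)phenyl]-8-(3-methylbut-2-enyl)-4H-chromen-4-one | CC(C)=CCc1cc(-c2cc(=O)c3c(O)cc(O)c(CC=C(C)C)c3o2)cc(CC=C(C)C)c1O | target

Total step count: 9. Longest linear sequence: 8 (steps 1–6, 8, 9).

**Steps most likely to fail**

Step 8. The carbene left after nitrogen loss may undergo 1,2-hydride migration from the neighbouring CH2 faster than the Wolff shift. The pyranone may also enter photochemistry of its own, or the six-electron closure onto the pyranone double bond may lag behind ketene dimerisation. The fallback uses known chemistry, sets out from 4 and comes back at 23; ring A is brought in ready-made instead of being annulated. Methyl 2,4,6-trihydroxybenzoate is protected with MOMCl and NaH in DMF as methyl 2,4,6-tris(methoxymethoxy)benzoate F1. The lithium enolate of 4 (LiHMDS, THF) is acylated by F1 in a crossed Claisen condensation to 1-[2,4,6-tris(methoxymethoxy)phenyl]-3-[3,5-bis(3-methylbut-2-enyl)-4-(triisopropylsilyloxy)phenyl]propane-1,3-dione F2. HCl in MeOH at 50 °C removes the three acetals and closes the pyranone; the symmetric ring A allows only one flavone, 5,7-dihydroxy-2-[3,5-bis(3-methylbut-2-enyl)-4-(triisopropylsilyloxy)phenyl]-4H-chromen-4-one F3. TIPSCl and imidazole silylate the 7-hydroxyl while the chelated 5-hydroxyl stays free, giving the 7-O-silyl flavone F4. Mitsunobu etherification with 3-methylbut-2-en-1-ol (PPh3, diisopropyl azodicarboxylate) gives the 5-O-prenyl ether F5. Eu(fod)3, europium tris(6,6,7,7,8,8,8-heptafluoro-2,2-dimethyloctane-3,5-dionate), in chlorobenzene at 85 °C then moves the prenyl group from O5 to C8 by a para-Claisen–Cope rearrangement and should deliver 23.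

Step 7. Ethynyllithium may disproportionate to Li2C2 and acetylene before oxygen transfer, and the volatile, moisture-sensitive ynol ether may hydrolyse or be lost on isolation. The fallback sets out from 15 and comes back at 17; the ynolate is made by heterocycle fragmentation instead of acetylide oxidation. Acetylene 15 takes up benzonitrile oxide (from N-hydroxybenzimidoyl chloride and Et3N) in a 1,3-dipolar cycloaddition to give 3-phenylisoxazole F6. LDA in THF at −78 °C removes H5 to give 5-lithio-3-phenylisoxazole F7, which should fragment to benzonitrile and lithium ethynolate 17. Compound 17 is silylated with TIPSOTf as in step 7, and 18 is separated from benzonitrile by distillation.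

Step 5. The Grignard reagent may attack the pyranone (conjugate addition at C2 or C6 with ring opening, or addition at C4) in competition with the amide. The fallback sets out from 6 and comes back at 12; the carbon nucleophile is softened to an organozinc and coupled under palladium catalysis. The dianion of 6 (LDA) is added to excess diethyl oxalate at −78 °C to give ethyl 6-aryl-2,4,6-trioxohexanoate F8. TsOH in toluene cyclises F8 to ethyl 6-[3,5-bis(3-methylbut-2-enyl)-4-(triisopropylsilyloxy)phenyl]-4-oxo-4H-pyran-2-carboxylate F9. Me3SnOH in ClCH2CH2Cl at 70 °C hydrolyses the ester to the pyranonecarboxylic acid F10 without base strong enough to open the ring. Oxalyl chloride with catalytic DMF gives the acid chloride F11. Bromide 10 is converted with Zn and LiCl in THF into (4-methylpent-3-enyl)zinc bromide F12. Negishi acylation of F11 with F12 under Pd(PPh3)4 catalysis at room temperature should give ketone 12.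

**Further compounds**
F1 | step 8 | methyl 2,4,6-tris(methoxymethoxy)benzoate | COCOc1cc(OCOC)c(C(=O)OC)c(OCOC)c1
F2 | step 8 | 1-[2,4,6-tris(methoxymethoxy)phenyl]-3-[3,5-bis(3-methylbut-2-enyl)-4-(triisopropylsilyloxy)phenyl]propane-1,3-dione | COCOc1cc(OCOC)c(C(=O)CC(=O)c2cc(CC=C(C)C)c(O[Si](C(C)C)(C(C)C)C(C)C)c(CC=C(C)C)c2)c(OCOC)c1
F3 | step 8 | 5,7-dihydroxy-2-[3,5-bis(3-methylbut-2-enyl)-4-(triisopropylsilyloxy)phenyl]-4H-chromen-4-one | CC(C)=CCc1cc(-c2cc(=O)c3c(O)cc(O)cc3o2)cc(CC=C(C)C)c1O[Si](C(C)C)(C(C)C)C(C)C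
F4 | step 8 | 5-hydroxy-2-[3,5-bis(3-methylbut-2-enyl)-4-(triisopropylsilyloxy)phenyl]-7-(triisopropylsilyloxy)-4H-chromen-4-one | CC(C)=CCc1cc(-c2cc(=O)c3c(O)cc(O[Si](C(C)C)(C(C)C)C(C)C)cc3o2)cc(CC=C(C)C)c1O[Si](C(C)C)(C(C)C)C(C)C
F5 | step 8 | 5-(3-methylbut-2-enyloxy)-2-[3,5-bis(3-methylbut-2-enyl)-4-(triisopropylsilyloxy)phenyl]-7-(triisopropylsilyloxy)-4H-chromen-4-one | CC(C)=CCOc1cc(O[Si](C(C)C)(C(C)C)C(C)C)cc2oc(-c3cc(CC=C(C)C)c(O[Si](C(C)C)(C(C)C)C(C)C)c(CC=C(C)C)c3)cc(=O)c12
F6 | step 7 | 3-phenylisoxazole | c1ccc(cc1)-c1ccon1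
F7 | step 7 | 5-lithio-3-phenylisoxazole | [Li]c1cc(-c2ccccc2)no1
F8 | step 5 | ethyl 6-[3,5-bis(3-methylbut-2-enyl)-4-(triisopropylsilyloxy)phenyl]-2,4,6-trioxohexanoate | CCOC(=O)C(=O)CC(=O)CC(=O)c1cc(CC=C(C)C)c(O[Si](C(C)C)(C(C)C)C(C)C)c(CC=C(C)C)c1
F9 | step 5 | ethyl 6-[3,5-bis(3-methylbut-2-enyl)-4-(triisopropylsilyloxy)phenyl]-4-oxo-4H-pyran-2-carboxylate | CCOC(=O)c1cc(=O)cc(-c2cc(CC=C(C)C)c(O[Si](C(C)C)(C(C)C)C(C)C)c(CC=C(C)C)c2)o1
F10 | step 5 | 6-[3,5-bis(3-methylbut-2-enyl)-4-(triisopropylsilyloxy)phenyl]-4-oxo-4H-pyran-2-carboxylic acid | OC(=O)c1cc(=O)cc(-c2cc(CC=C(C)C)c(O[Si](C(C)C)(C(C)C)C(C)C)c(CC=C(C)C)c2)o1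
F11 | step 5 | 6-[3,5-bis(3-methylbut-2-enyl)-4-(triisopropylsilyloxy)phenyl]-4-oxo-4H-pyran-2-carbonyl chloride | ClC(=O)c1cc(=O)cc(-c2cc(CC=C(C)C)c(O[Si](C(C)C)(C(C)C)C(C)C)c(CC=C(C)C)c2)o1
F12 | step 5 | (4-methylpent-3-enyl)zinc bromide | CC(C)=CCC[Zn]Br
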